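The synthesis rests on disconnecting the C1–C2 oxirane to a C1'(OH)–C1=C2 allylic alcohol in which the cyclohexene ring is stored as a quinone bisketal. One titanium–tartrate epoxidation, run as a kinetic resolution, forms both oxirane C–O bonds, sets C1 and C2 and selects the S carbinol C1'; it exploits the anti 2,3-epoxy alcohol that C1' forms with the oxirane fused to the cyclohexene ring. Its precursor is the racemic (Z)-3-iodobutenyl carbinol on a 3,3,6,6-tetramethoxycyclohexa-1,4-diene with silylated CH2OH. Ketal hydrolysis, carbonyl reduction anti to the oxirane and a late Suzuki coupling with a terpenoid (E)-alkenylboronate complete the skeleton.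

Key step: step 7

Atom labels: cyclohexene ring C1 (bears the side chain), C2, C3, C4 (bears CH2O), C5, C6; side chain C1'(OH)–C2'=C3'(CH3)–C4'=C5'; cyclohexane ring C6' (CH), C7' (CMe2), C8' (CHO), C9', C10', C11' (C(CH3)O).

Assumption: all ketal-containing intermediates are purified on triethylamine-deactivated silica.

Design choices: the ketals are hydrolysed and the carbonyls reduced before the fragment coupling, so the acid step is over before the dienyl carbinol exists. The C8' hydroxyl is carried as a TES ether, because a free cis-1,3 hydroxy aldehyde would close to a bridged lactol.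

Step 1
Reactants: 1 4-bromo-2,5-dimethoxybenzaldehyde
Product: 2 (4-bromo-2,5-dimethoxyphenyl)methanol
Conditions: NaBH4, MeOH, 0 °C
Reagents that add atoms: none
Why: Borohydride reduction of the aryl aldehyde to the benzylic alcohol is chemoselective, the aryl bromide and the methyl ethers being inert to NaBH4.

Step 2
Reactants: 2 (4-bromo-2,5-dimethoxyphenyl)methanol
Product: 3 [(4-bromo-2,5-dimethoxyphenyl)methoxy](tert-butyl)dimethylsilane
Conditions: TBSCl, imidazole, DMF, rt
Reagents that add atoms: tert-butyldimethylsilyl chloride, CC(C)(C)[Si](C)(C)Cl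
Why: Imidazole-promoted silylation of the unhindered primary alcohol masks the hydroxyl that would otherwise direct the epoxidation of step 7 to C4=C5.

Step 3
Reactants: 3 [(4-bromo-2,5-dimethoxyphenyl)methoxy](tert-butyl)dimethylsilane
Product: 4 {[4-bromo-3,3,6,6-tetramethoxycyclohexa-1,4-dien-1-yl]methoxy}(tert-butyl)dimethylsilane
Conditions: Pt anode, 1% KOH/MeOH, constant current, undivided cell, 0 °C
Reagents that add atoms: methanol, CO
Why: Anodic two-electron oxidation of a 1,4-dimethoxyarene in basic methanol (anodic bisketalisation, established for 2-bromo-1,4-dimethoxyarenes) adds methoxide at both methoxy-bearing carbons, and the basic medium preserves the ketals and the silyl ether.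

Step 4
Reactants: 5 but-2-yn-1-ol
Product: 6 but-2-ynal
Conditions: activated MnO2, CH2Cl2, rt; filtration, careful distillation
Reagents that add atoms: none
Why: Manganese dioxide oxidises the propargylic alcohol to the aldehyde without over-oxidation, and the volatile ynal is used at once.

Step 5
Reactants: 4 {[4-bromo-3,3,6,6-tetramethoxycyclohexa-1,4-dien-1-yl]methoxy}(tert-butyl)dimethylsilane; 6 but-2-ynal
Product: 8 rac-1-[4-({[tert-butyl(dimethyl)silyl]oxy}methyl)-3,3,6,6-tetramethoxycyclohexa-1,4-dien-1-yl]but-2-yn-1-ol, via lithiated bisketal 7 (not isolated)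
Conditions: n-BuLi, THF, −78 °C; then 6, −78 → −40 °C; H2O
Reagents that add atoms: none
Why: Bromine–lithium exchange of the vinylic bromide gives an alkenyllithium stabilised by the neighbouring ketal oxygens, which adds 1,2 to the ynal (organolithium carbonyl addition) and creates C1' as a racemate.

Step 6
Reactants: 8 rac-1-[4-({[tert-butyl(dimethyl)silyl]oxy}methyl)-3,3,6,6-tetramethoxycyclohexa-1,4-dien-1-yl]but-2-yn-1-ol
Product: 10 rac-(2Z)-1-[4-({[tert-butyl(dimethyl)silyl]oxy}methyl)-3,3,6,6-tetramethoxycyclohexa-1,4-dien-1-yl]-3-iodobut-2-en-1-ol, via cyclic alkenylalanate 9 (not isolated)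
Conditions: Red-Al, THF, 0 °C → rt; then I2, THF, −78 °C; Rochelle salt, Na2S2O3
Reagents that add atoms: iodine, II
Why: Hydroxyl-directed trans-hydroalumination of the propargylic alcohol delivers hydride to C2' and aluminium to C3' in a five-membered alanate, and iodinolysis with retention gives the vinyl iodide with iodine cis to C1' (Z), the ketals and the silyl ether being inert to the hydride.

Step 7
Reactants: 10 rac-(2Z)-1-[4-({[tert-butyl(dimethyl)silyl]oxy}methyl)-3,3,6,6-tetramethoxycyclohexa-1,4-dien-1-yl]-3-iodobut-2-en-1-ol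
Product: 11 (1S,2Z)-1-[(1S,6R)-4-({[tert-butyl(dimethyl)silyl]oxy}methyl)-2,2,5,5-tetramethoxy-7-oxabicyclo[4.1.0]hept-3-en-1-yl]-3-iodobut-2-en-1-ol
Conditions: Ti(OiPr)4 (1.0 equiv), L-(+)-DIPT (1.2 equiv), TBHP (0.5 equiv), 4 Å MS, CH2Cl2, −20 °C; sat. aq. Na2SO4
Reagents that add atoms: tert-butyl hydroperoxide, CC(C)(C)OO
Why: After exchange of the C1' alkoxide and the alkyl peroxide onto the dimeric titanium tartrate, the distal peroxide oxygen is passed inside the complex to the C1=C2 π bond on the face that L-(+)-DIPT leaves open (Katsuki–Sharpless epoxidation used as a kinetic resolution of a secondary allylic alcohol; closest precedent class: 1-cycloalkenyl carbinols). The oxirane ring closes by concerted syn [2+1] addition of one oxygen atom across C1=C2, both C–O bonds forming in a single spiro-type transition state and not by an exo or endo displacement. C1 (S) and C2 (R) are set together by the tartrate-selected face, and their anti (erythro) relation to C1' comes from the reactive rotamer in which C1'–H lies beside the C6 ketal (A1,2 strain) and the iodoalkenyl group points away from the catalyst. Only the S enantiomer can adopt this rotamer on the open face, so C1' (S) is selected, not created, and the R enantiomer of 10 stays behind and can be recycled by oxidation and reduction. The step needs chemoselectivity for C1=C2 over C2'=C3' and C4=C5: the iodoalkene carries iodine cis to C1' (A1,3 strain, inductive deactivation) and is the mismatched alkene of the S enantiomer, and C4=C5 has no directing hydroxyl because its CH2OH is silylated. Half an equivalent of peroxide keeps the conversion below one half so that the enantiomeric purity of 11 should stay high, and the sieve-dried complex at −20 °C is mild enough for the acid-labile ketals.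

Step 8
Reactants: 11 (1S,2Z)-1-[(1S,6R)-4-({[tert-butyl(dimethyl)silyl]oxy}methyl)-2,2,5,5-tetramethoxy-7-oxabicyclo[4.1.0]hept-3-en-1-yl]-3-iodobut-2-en-1-ol
Product: 12 (1S,6R)-4-({[tert-butyl(dimethyl)silyl]oxy}methyl)-1-[(1S,2Z)-1-hydroxy-3-iodobut-2-en-1-yl]-7-oxabicyclo[4.1.0]hept-3-ene-2,5-dione
Conditions: montmorillonite K10, wet CH2Cl2, rt
Reagents that add atoms: water, O
Why: Acid-catalysed hydrolysis of the two allylic dimethyl ketals on the clay (conditions used for dimethyl ketals of epoxyquinones) unmasks C3 and C6 as ketones, while the oxirane, whose carbons are flanked by ketal or carbonyl carbons and resist ionisation, the iodoalkenyl carbinol and the silyl ether should survive the mild heterogeneous acid.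

Step 9
Reactants: 12 (1S,6R)-4-({[tert-butyl(dimethyl)silyl]oxy}methyl)-1-[(1S,2Z)-1-hydroxy-3-iodobut-2-en-1-yl]-7-oxabicyclo[4.1.0]hept-3-ene-2,5-dione
Product: 13 (1S,2S,5R,6S)-4-({[tert-butyl(dimethyl)silyl]oxy}methyl)-1-[(1S,2Z)-1-hydroxy-3-iodobut-2-en-1-yl]-7-oxabicyclo[4.1.0]hept-3-ene-2,5-diol
Conditions: NaBH4, CeCl3·7H2O, MeOH, −78 °C
Reagents that add atoms: none
Why: Luche reduction adds hydride 1,2 to both cerium-activated carbonyls from the oxirane face, the face used in Luche reductions of cyclic α,β-epoxy ketones and the one not covered by the C1 side chain lying anti to the oxirane oxygen, so that C3 (R) and C6 (S) should both carry hydroxyl anti to the oxirane.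

Step 10
Reactants: 14 geranyl acetate [(2E)-3,7-dimethylocta-2,6-dien-1-yl acetate]
Product: 15 (2E)-5-[(2R)-3,3-dimethyloxiran-2-yl]-3-methylpent-2-en-1-yl acetate
Conditions: D-fructose-derived Shi ketone (30 mol%), Oxone, K2CO3, Bu4NHSO4, borate–EDTA buffer, MeCN/DMM/H2O, 0 °C
Reagents that add atoms: potassium peroxymonosulfate (Oxone), [K+].[O-]S(=O)(=O)OO
Why: Shi asymmetric epoxidation with the chiral dioxirane attacks the electron-rich 6,7-alkene in preference to the 2,3-alkene deactivated by the allylic acetate, and the spiro transition state with the D-fructose-derived ketone sets the oxirane CH (later C8') as R.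

Step 11
Reactants: 15 (2E)-5-[(2R)-3,3-dimethyloxiran-2-yl]-3-methylpent-2-en-1-yl acetate
Product: 16 [(1S,3R)-3-hydroxy-2,2-dimethyl-6-methylidenecyclohexyl]methyl acetate
Conditions: Cp2TiCl2 (2.5 equiv), Mn, THF, rt; then dil. HCl
Reagents that add atoms: none
Why: Titanocene(III) opens the oxirane homolytically at the tertiary carbon (Nugent–RajanBabu reagent) and the radical cyclises 6-endo onto the 2,3-alkene through a chair with the titanoxy group and CH2OAc equatorial, which sets C6' cis to the C8' oxygen, before a second Ti(III) traps the tertiary radical and β-hydride elimination gives the exocyclic alkene, a reaction known for epoxygeranyl acetate.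

Step 12
Reactants: 16 [(1S,3R)-3-hydroxy-2,2-dimethyl-6-methylidenecyclohexyl]methyl acetate
Product: 17 [(1S,3R)-2,2-dimethyl-6-methylidene-3-[(triethylsilyl)oxy]cyclohexyl]methyl acetate
Conditions: TESOTf, 2,6-lutidine, CH2Cl2, −78 → 0 °C
Reagents that add atoms: triethylsilyl trifluoromethanesulfonate, CC[Si](CC)(CC)OS(=O)(=O)C(F)(F)F
Why: Silylation of the hindered secondary alcohol with the silyl triflate keeps this cis-1,3 hydroxyl from closing to a bridged lactol at the aldehyde stage, and the TES ether is shed together with the TBS ether in the last step.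

Step 13
Reactants: 17 [(1S,3R)-2,2-dimethyl-6-methylidene-3-[(triethylsilyl)oxy]cyclohexyl]methyl acetate
Product: 18 [(3R,4S,6R)-5,5-dimethyl-6-[(triethylsilyl)oxy]-1-oxaspiro[2.5]octan-4-yl]methyl acetate
Conditions: mCPBA, NaHCO3, CH2Cl2, 0 °C
Reagents that add atoms: 3-chloroperoxybenzoic acid, OOC(=O)c1cccc(Cl)c1
Why: Prilezhaev epoxidation of the exocyclic alkene takes place on the face away from the axial C7' methyl group, which is syn-axial to the other face, as in the analogous drimane exocyclic alkenes, so that the new oxirane oxygen is equatorial and C11' is set.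

Step 14
Reactants: 18 [(3R,4S,6R)-5,5-dimethyl-6-[(triethylsilyl)oxy]-1-oxaspiro[2.5]octan-4-yl]methyl acetate
Product: 19 (1R,2S,4R)-2-(hydroxymethyl)-1,3,3-trimethyl-4-[(triethylsilyl)oxy]cyclohexan-1-ol
Conditions: LiAlH4, THF, 0 °C → rt; aqueous work-up
Reagents that add atoms: none
Why: Hydride opens the spiro-oxirane by SN2 attack at its CH2 group, which leaves the C11' oxygen in place as the equatorial tertiary alcohol with an axial methyl group, and the same reagent reduces the acetate to the primary alcohol.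

Step 15
Reactants: 19 (1R,2S,4R)-2-(hydroxymethyl)-1,3,3-trimethyl-4-[(triethylsilyl)oxy]cyclohexan-1-ol
Product: 20 (1R,3R,6R)-6-hydroxy-2,2,6-trimethyl-3-[(triethylsilyl)oxy]cyclohexane-1-carbaldehyde
Conditions: TPAP (5 mol%), NMO, 4 Å MS, CH2Cl2, rt
Reagents that add atoms: none
Why: Ley–Griffith oxidation converts the only oxidisable (primary) alcohol into the aldehyde under neutral conditions that should spare the tertiary alcohol, the TES ether and the configuration at C6', where the formyl group is equatorial.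

Step 16
Reactants: 20 (1R,3R,6R)-6-hydroxy-2,2,6-trimethyl-3-[(triethylsilyl)oxy]cyclohexane-1-carbaldehyde
Product: 21 (1R,2R,4R)-1,3,3-trimethyl-2-[(E)-2-(4,4,5,5-tetramethyl-1,3,2-dioxaborolan-2-yl)ethenyl]-4-[(triethylsilyl)oxy]cyclohexan-1-ol
Conditions: Cl2CHBpin, CrCl2, LiI, THF, rt
Reagents that add atoms: 2-(dichloromethyl)-4,4,5,5-tetramethyl-1,3,2-dioxaborolane, CC1(C)OB(C(Cl)Cl)OC1(C)C
Why: Takai–Utimoto boryl olefination, in which the gem-dichromium species made from the dihalomethylboronate adds to the aldehyde and eliminates, gives the (E)-alkenylboronate selectively and tolerates the tertiary hydroxyl and the silyl ether.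

Step 17
Reactants: 13 (1S,2S,5R,6S)-4-({[tert-butyl(dimethyl)silyl]oxy}methyl)-1-[(1S,2Z)-1-hydroxy-3-iodobut-2-en-1-yl]-7-oxabicyclo[4.1.0]hept-3-ene-2,5-diol; 21 (1R,2R,4R)-1,3,3-trimethyl-2-[(E)-2-(4,4,5,5-tetramethyl-1,3,2-dioxaborolan-2-yl)ethenyl]-4-[(triethylsilyl)oxy]cyclohexan-1-ol
Product: 22 (1R,2S,5R,6S)-4-({[tert-butyl(dimethyl)silyl]oxy}methyl)-1-[(1S,2Z,4E)-1-hydroxy-5-{(1R,3R,6R)-6-hydroxy-2,2,6-trimethyl-3-[(triethylsilyl)oxy]cyclohexyl}-3-methylpenta-2,4-dien-1-yl]-7-oxabicyclo[4.1.0]hept-3-ene-2,5-diol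
Conditions: Pd(dppf)Cl2·CH2Cl2 (10 mol%), K3PO4, THF/H2O, degassed, rt
Reagents that add atoms: none
Why: Suzuki–Miyaura coupling of the (Z)-alkenyl iodide with the (E)-alkenylboronate forms the C3'–C4' bond with retention of both alkene geometries, and the mild phosphate base at room temperature should leave the epoxy triol and the silyl ethers untouched.

Step 18
Reactants: 22 (1R,2S,5R,6S)-4-({[tert-butyl(dimethyl)silyl]oxy}methyl)-1-[(1S,2Z,4E)-1-hydroxy-5-{(1R,3R,6R)-6-hydroxy-2,2,6-trimethyl-3-[(triethylsilyl)oxy]cyclohexyl}-3-methylpenta-2,4-dien-1-yl]-7-oxabicyclo[4.1.0]hept-3-ene-2,5-diol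
Product: 23 (1R,2S,5R,6S)-1-{(1S,2Z,4E)-5-[(1R,3R,6R)-3,6-dihydroxy-2,2,6-trimethylcyclohexyl]-1-hydroxy-3-methylpenta-2,4-dien-1-yl}-4-(hydroxymethyl)-7-oxabicyclo[4.1.0]hept-3-ene-2,5-diol
Conditions: HF·pyridine, pyridine, THF, 0 °C → rt
Reagents that add atoms: none
Why: Fluoride-mediated desilylation with pyridine-buffered HF·pyridine removes the primary TBS and the secondary TES ether without the basic conditions that could trigger epoxide migration in the trans-epoxy alcohols.

Compound list

1 | 4-bromo-2,5-dimethoxybenzaldehyde | COc1cc(C=O)c(OC)cc1Br | starting material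
2 | (4-bromo-2,5-dimethoxyphenyl)methanol | COc1cc(CO)c(OC)cc1Br | intermediate
3 | [(4-bromo-2,5-dimethoxyphenyl)methoxy](tert-butyl)dimethylsilane | COc1cc(CO[Si](C)(C)C(C)(C)C)c(OC)cc1Br | intermediate
4 | {[4-bromo-3,3,6,6-tetramethoxycyclohexa-1,4-dien-1-yl]methoxy}(tert-butyl)dimethylsilane | COC1(OC)C=C(CO[Si](C)(C)C(C)(C)C)C(OC)(OC)C=C1Br | intermediate
5 | but-2-yn-1-ol | CC#CCO | starting material
6 | but-2-ynal | CC#CC=O | intermediate
7 | [4-({[tert-butyl(dimethyl)silyl]oxy}methyl)-3,3,6,6-tetramethoxycyclohexa-1,4-dien-1-yl]lithium (lithiated bisketal) | [Li]C1=CC(OC)(OC)C(CO[Si](C)(C)C(C)(C)C)=CC1(OC)OC | intermediate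
8 | rac-1-[4-({[tert-butyl(dimethyl)silyl]oxy}methyl)-3,3,6,6-tetramethoxycyclohexa-1,4-dien-1-yl]but-2-yn-1-ol | CC#CC(O)C1=CC(OC)(OC)C(CO[Si](C)(C)C(C)(C)C)=CC1(OC)OC | intermediate
9 | sodium 2,2-bis(2-methoxyethoxy)-3-methyl-5-(ring)-2,5-dihydro-1,2-oxaluminol-2-uide (cyclic alkenylalanate; Al on C3', O on C1') | [Na+].CC1=CC(O[Al-]1(OCCOC)OCCOC)C1=CC(OC)(OC)C(CO[Si](C)(C)C(C)(C)C)=CC1(OC)OC | intermediate
10 | rac-(2Z)-1-[4-({[tert-butyl(dimethyl)silyl]oxy}methyl)-3,3,6,6-tetramethoxycyclohexa-1,4-dien-1-yl]-3-iodobut-2-en-1-ol | CC(=C/C(O)C1=CC(OC)(OC)C(CO[Si](C)(C)C(C)(C)C)=CC1(OC)OC)/I | intermediate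
11 | (1S,2Z)-1-[(1S,6R)-4-({[tert-butyl(dimethyl)silyl]oxy}methyl)-2,2,5,5-tetramethoxy-7-oxabicyclo[4.1.0]hept-3-en-1-yl]-3-iodobut-2-en-1-ol | CC(=C/[C@H](O)[C@]12O[C@H]1C(OC)(OC)C(CO[Si](C)(C)C(C)(C)C)=CC2(OC)OC)/I | intermediate
12 | (1S,6R)-4-({[tert-butyl(dimethyl)silyl]oxy}methyl)-1-[(1S,2Z)-1-hydroxy-3-iodobut-2-en-1-yl]-7-oxabicyclo[4.1.0]hept-3-ene-2,5-dione | CC(=C/[C@H](O)[C@]12O[C@H]1C(=O)C(CO[Si](C)(C)C(C)(C)C)=CC2=O)/I | intermediate
13 | (1S,2S,5R,6S)-4-({[tert-butyl(dimethyl)silyl]oxy}methyl)-1-[(1S,2Z)-1-hydroxy-3-iodobut-2-en-1-yl]-7-oxabicyclo[4.1.0]hept-3-ene-2,5-diol | CC(=C/[C@H](O)[C@]12O[C@H]1[C@H](O)C(CO[Si](C)(C)C(C)(C)C)=C[C@@H]2O)/I | intermediate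
14 | geranyl acetate, (2E)-3,7-dimethylocta-2,6-dien-1-yl acetate | CC(=O)OC/C=C(\C)CCC=C(C)C | starting material
15 | (2E)-5-[(2R)-3,3-dimethyloxiran-2-yl]-3-methylpent-2-en-1-yl acetate | CC(=O)OC/C=C(\C)CC[C@H]1OC1(C)C | intermediate
16 | [(1S,3R)-3-hydroxy-2,2-dimethyl-6-methylidenecyclohexyl]methyl acetate | CC(=O)OC[C@@H]1C(C)(C)[C@H](O)CCC1=C | intermediate
17 | [(1S,3R)-2,2-dimethyl-6-methylidene-3-[(triethylsilyl)oxy]cyclohexyl]methyl acetate | CC(=O)OC[C@@H]1C(C)(C)[C@H](O[Si](CC)(CC)CC)CCC1=C | intermediate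
18 | [(3R,4S,6R)-5,5-dimethyl-6-[(triethylsilyl)oxy]-1-oxaspiro[2.5]octan-4-yl]methyl acetate | CC(=O)OC[C@@H]1C(C)(C)[C@H](O[Si](CC)(CC)CC)CC[C@]12CO2 | intermediate
19 | (1R,2S,4R)-2-(hydroxymethyl)-1,3,3-trimethyl-4-[(triethylsilyl)oxy]cyclohexan-1-ol | OC[C@@H]1C(C)(C)[C@H](O[Si](CC)(CC)CC)CC[C@@]1(C)O | intermediate
20 | (1R,3R,6R)-6-hydroxy-2,2,6-trimethyl-3-[(triethylsilyl)oxy]cyclohexane-1-carbaldehyde | O=C[C@@H]1C(C)(C)[C@H](O[Si](CC)(CC)CC)CC[C@@]1(C)O | intermediate
21 | (1R,2R,4R)-1,3,3-trimethyl-2-[(E)-2-(4,4,5,5-tetramethyl-1,3,2-dioxaborolan-2-yl)ethenyl]-4-[(triethylsilyl)oxy]cyclohexan-1-ol | CC1(C)OB(/C=C/[C@@H]2C(C)(C)[C@H](O[Si](CC)(CC)CC)CC[C@@]2(C)O)OC1(C)C | intermediate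
22 | (1R,2S,5R,6S)-4-({[tert-butyl(dimethyl)silyl]oxy}methyl)-1-[(1S,2Z,4E)-1-hydroxy-5-{(1R,3R,6R)-6-hydroxy-2,2,6-trimethyl-3-[(triethylsilyl)oxy]cyclohexyl}-3-methylpenta-2,4-dien-1-yl]-7-oxabicyclo[4.1.0]hept-3-ene-2,5-diol | CC(=C/[C@H](O)[C@]12O[C@H]1[C@H](O)C(CO[Si](C)(C)C(C)(C)C)=C[C@@H]2O)/C=C/[C@@H]1C(C)(C)[C@H](O[Si](CC)(CC)CC)CC[C@@]1(C)O | intermediate
23 | (1R,2S,5R,6S)-1-{(1S,2Z,4E)-5-[(1R,3R,6R)-3,6-dihydroxy-2,2,6-trimethylcyclohexyl]-1-hydroxy-3-methylpenta-2,4-dien-1-yl}-4-(hydroxymethyl)-7-oxabicyclo[4.1.0]hept-3-ene-2,5-diol | CC(=C/[C@H](O)[C@]12O[C@H]1[C@H](O)C(CO)=C[C@@H]2O)/C=C/[C@@H]1C(C)(C)[C@H](O)CC[C@@]1(C)O | target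

Total step count: 18.
Longest linear sequence: 10 steps (steps 1, 2, 3, 5, 6, 7, 8, 9, 17, 18); the terpenoid branch contributes steps 10–16 and the ynal branch step 4.

Steps most likely to fail

Step 7. Oxygen transfer to C1=C2, which is flanked by two ketal carbons and is therefore hindered and inductively deactivated, may become so slow that the two enantiomers are no longer told apart, or the titanium may ionise a ketal. The fallback separates the resolution from the epoxidation and hands the face selection to the substrate. It sets out from 10: esterification with (S)-O-methylmandelic acid (DCC, DMAP) gives two diastereomeric esters, and the O-methylmandelate of the S carbinol F1 is isolated by chromatography. Methanolysis (K2CO3, MeOH) gives the enantiopure S carbinol F2. Vanadium-catalysed hydroxyl-directed epoxidation (VO(acac)2, TBHP, CH2Cl2, 0 °C) then relies on A1,2 strain between the C6 ketal and the C1' substituent, which for allylic alcohols substituted on the carbinol-bearing alkene carbon gives the anti epoxy alcohol, and the sequence comes back to the route at 11.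

Step 9. Facial selection may be poor at C3, where only the oxirane differentiates the two faces, or the enedione may be reduced 1,4. The fallback replaces external facial control by intramolecular delivery and inversion. It sets out from 12: tetramethylammonium triacetoxyborohydride (AcOH/MeCN, −30 °C) is bound by the C1' hydroxyl and reduces only C6 through a six-membered transition state (Evans–Saksena reduction), giving the 1,3-anti C6-hydroxy C3-enone F3. Luche reduction of the remaining carbonyl then gives, in the unfavourable case, the C3 epimer of 13 F4. Its least hindered allylic hydroxyl is inverted by Mitsunobu reaction with 4-nitrobenzoic acid (PPh3, DIAD, THF, 0 °C) to the anti C3 4-nitrobenzoate F5, and K2CO3/MeOH at 0 °C comes back to the route at 13.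

Step 16. Addition of the bulky gem-dichromium reagent to an aldehyde carbon flanked by two quaternary centres may be slow, so that protonation of the reagent by the tertiary hydroxyl and β-elimination of the aldol compete. The fallback is an anionic boron–Wittig olefination on a fully protected aldehyde. It sets out from 19: TESOTf/2,6-lutidine gives the tris-TES ether F6, and Swern oxidation cleaves the primary TES ether oxidatively to the bis-TES aldehyde F7. Lithiated bis(pinacolboryl)methane (CH2(Bpin)2, LiTMP, THF, −78 °C → rt) adds and eliminates a boronate oxide to give the bis-TES (E)-alkenylboronate F8. Suzuki coupling with 13 under the conditions of step 17 gives the tris-silyl ether F9, and the HF·pyridine treatment of step 18 comes back to the route at 23.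

Further compounds

F1 | step 7 | (1S,2Z)-1-[4-({[tert-butyl(dimethyl)silyl]oxy}methyl)-3,3,6,6-tetramethoxycyclohexa-1,4-dien-1-yl]-3-iodobut-2-en-1-yl (2S)-2-methoxy-2-phenylacetate | CC(=C/[C@H](OC(=O)[C@@H](OC)c1ccccc1)C1=CC(OC)(OC)C(CO[Si](C)(C)C(C)(C)C)=CC1(OC)OC)/I
F2 | step 7 | (1S,2Z)-1-[4-({[tert-butyl(dimethyl)silyl]oxy}methyl)-3,3,6,6-tetramethoxycyclohexa-1,4-dien-1-yl]-3-iodobut-2-en-1-ol | CC(=C/[C@H](O)C1=CC(OC)(OC)C(CO[Si](C)(C)C(C)(C)C)=CC1(OC)OC)/I
F3 | step 9 | C6-hydroxy C3-enone: 12 with C6 reduced to the S carbinol (OH anti to the oxirane), C3 still a ketone | CC(=C/[C@H](O)[C@]12O[C@H]1C(=O)C(CO[Si](C)(C)C(C)(C)C)=C[C@@H]2O)/I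
F4 | step 9 | C3 epimer of 13 (C3–OH syn to the oxirane) | CC(=C/[C@H](O)[C@]12O[C@H]1[C@@H](O)C(CO[Si](C)(C)C(C)(C)C)=C[C@@H]2O)/I
F5 | step 9 | C3 4-nitrobenzoate of 13 (ester anti to the oxirane) | CC(=C/[C@H](O)[C@]12O[C@H]1[C@H](OC(=O)c1ccc(cc1)[N+](=O)[O-])C(CO[Si](C)(C)C(C)(C)C)=C[C@@H]2O)/I
F6 | step 16 | tris-TES ether of the triol corresponding to 19 | CC[Si](CC)(CC)OC[C@@H]1C(C)(C)[C@H](O[Si](CC)(CC)CC)CC[C@@]1(C)O[Si](CC)(CC)CC
F7 | step 16 | (1R,3R,6R)-2,2,6-trimethyl-3,6-bis[(triethylsilyl)oxy]cyclohexane-1-carbaldehyde | O=C[C@@H]1C(C)(C)[C@H](O[Si](CC)(CC)CC)CC[C@@]1(C)O[Si](CC)(CC)CC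
F8 | step 16 | O-triethylsilyl ether of 21 (bis-TES (E)-alkenylboronate) | CC1(C)OB(/C=C/[C@@H]2C(C)(C)[C@H](O[Si](CC)(CC)CC)CC[C@@]2(C)O[Si](CC)(CC)CC)OC1(C)C
F9 | step 16 | C11'-O-triethylsilyl ether of 22 | CC(=C/[C@H](O)[C@]12O[C@H]1[C@H](O)C(CO[Si](C)(C)C(C)(C)C)=C[C@@H]2O)/C=C/[C@@H]1C(C)(C)[C@H](O[Si](CC)(CC)CC)CC[C@@]1(C)O[Si](CC)(CC)CC
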